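**Retrosynthetic overview**
- The benzene ring is bought. 1,4-Dibromobenzene (1) is taken to the centrosymmetric tetrahalide 2. Its two iodines mark the future C3a and C6, its two bromines C4 and C7, and its two hydrogens C7a and C5.
- Both azulene ring systems are bought as guaiazulene (3). One equivalent becomes the alkyne 5 by way of the iodide 4.
- Key disconnection: the five-membered ring of 6 is the only ring built. It opens to 2 + 5 + CO. Either iodide of 2 gives the same product, and afterwards every remaining ring position is different.
- The C6–azulenyl bond of 7 opens to the iodide 6 and a C–H bond of 3.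
- The C4–CHO of 8 and the C7–CH3 of 9 (the target) come from the two bromine place-holders. They are told apart by crowding.

Assumption: the SMILES has no stereodescriptor and the molecule has no stereocentre. The two azulenyl–core axes are taken as not configurationally fixed, so nothing has to be set or resolved.

"Guaiazulen-3-yl" means 7-isopropyl-1,4-dimethylazulen-3-yl. It is bonded through the free five-ring carbon that faces the 4-methyl group.

**Step 1**
Reactants: 1 1,4-dibromobenzene
Product: 2 1,4-dibromo-2,5-diiodobenzene
Conditions: NIS (2.2 equiv), conc. H2SO4, 0 °C to rt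
Reagents that add atoms: N-iodosuccinimide O=C1CCC(=O)N1I
Why: Electrophilic aromatic iodination with the protonated N-iodoimide works even on this deactivated ring; all four free positions of 1 are equivalent, and the first iodine steers the second para to itself, so only the centrosymmetric 2,5-isomer forms.

**Step 2**
Reactants: 3 guaiazulene (7-isopropyl-1,4-dimethylazulene)
Product: 5 3-(prop-1-yn-1-yl)guaiazulene, via 3-iodoguaiazulene 4 (not isolated)
Conditions: NIS (1.0 equiv), THF, −40 °C, dark; then Bu3SnC≡CMe (1.3 equiv), Pd(PPh3)4 (5 mol %), CuI (10 mol %), −40 °C to rt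
Reagents that add atoms: N-iodosuccinimide O=C1CCC(=O)N1I (iodine of 4); tributyl(prop-1-yn-1-yl)stannane CC#C[Sn](CCCC)(CCCC)CCCC
Why: Electrophilic aromatic substitution of guaiazulene goes only to C3, the one free position of the electron-rich five-membered ring, and a neutral Stille coupling in the same flask consumes the labile iodide 4 before it decomposes.

**Step 3 (key step)**
Reactants: 2 1,4-dibromo-2,5-diiodobenzene; 5 3-(prop-1-yn-1-yl)guaiazulene
Product: 6 4,7-dibromo-6-iodo-3-methyl-2-(guaiazulen-3-yl)-1H-inden-1-one
Conditions: Pd(OAc)2 (10 mol %), PPh3 (20 mol %), CsO2CCMe3 (2.5 equiv), CO (1 atm), DMF, 100 °C; 2 in threefold excess, surplus recovered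
Reagents that add atoms: carbon monoxide [C-]#[O+]
Why: Proposed new method: zerovalent palladium inserts into either of the two equivalent carbon–iodine bonds far faster than into carbon–bromine; syn-carbopalladation of 5 then puts the aryl group on the methyl-bearing alkyne carbon and palladium next to the bulky azulenyl group (Larock regiochemistry); the vinylpalladium closes by pivalate-assisted palladation of the only free ortho C–H, which the neighbouring bromine acidifies, and CO insertion with reductive elimination gives the ketone; the closest known reactions are the Larock carbonylative annulation of o-iodophenols with internal alkynes (alkyne inserts before CO) and the Larock cyclocarbonylation of o-halobiaryls to fluorenones (acylpalladium closing on C–H); no stereocentre is formed.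

**Step 4**
Reactants: 6 4,7-dibromo-6-iodo-3-methyl-2-(guaiazulen-3-yl)-1H-inden-1-one; 3 guaiazulene
Product: 7 4,7-dibromo-2,6-bis(guaiazulen-3-yl)-3-methyl-1H-inden-1-one
Conditions: Pd(OAc)2 (5 mol %), PPh3 (10 mol %), PivOH (30 mol %), K2CO3 (1.5 equiv), DMAc, 100 °C
Reagents that add atoms: none
Why: Palladium-catalysed direct C–H arylation (carboxylate-assisted electrophilic palladation) is known for guaiazulene and in a polar amide solvent goes to its most nucleophilic carbon C3, while the PPh3 catalyst inserts into the carbon–iodine bond of 6 well before either carbon–bromine bond.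

**Step 5**
Reactants: 7 4,7-dibromo-2,6-bis(guaiazulen-3-yl)-3-methyl-1H-inden-1-one
Product: 8 7-bromo-2,6-bis(guaiazulen-3-yl)-3-methyl-1-oxo-1H-indene-4-carbaldehyde
Conditions: PdCl2(PPh3)2 (5 mol %), HCO2Na (1.5 equiv), CO (1 atm), DMF, 100 °C
Reagents that add atoms: carbon monoxide [C-]#[O+]
Why: Palladium-catalysed reductive carbonylation (formylation with CO, formate as hydride source) should pick the C4 bromide, which has a free C5–H neighbour, over the C7 bromide, which is walled in by the C6 azulenyl group and the carbonyl-bearing ring-fusion carbon.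

**Step 6**
Reactants: 8 7-bromo-2,6-bis(guaiazulen-3-yl)-3-methyl-1-oxo-1H-indene-4-carbaldehyde
Product: 9 2,6-bis(guaiazulen-3-yl)-3,7-dimethyl-1-oxo-1H-indene-4-carbaldehyde (target)
Conditions: MeB(OH)2 (3 equiv), Pd(OAc)2 (5 mol %), SPhos (10 mol %), K3PO4 (3 equiv), toluene/H2O, 100 °C
Reagents that add atoms: methylboronic acid CB(O)O
Why: Suzuki–Miyaura methylation with a bulky electron-rich biarylphosphine is the standard answer to doubly flanked aryl bromides; the small methyl group transfers easily, and the reagents leave the aldehyde, the enone and both azulenes untouched; the product has no stereocentre.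

**Compound list**
1 | 1,4-dibromobenzene | Brc1ccc(Br)cc1 | starting material
2 | 1,4-dibromo-2,5-diiodobenzene | Brc1cc(I)c(Br)cc1I | intermediate
3 | guaiazulene (7-isopropyl-1,4-dimethylazulene) | c1cc(C)c2cc(C(C)C)ccc(C)c1-2 | starting material
4 | 3-iodoguaiazulene | Ic1cc(C)c2cc(C(C)C)ccc(C)c1-2 | intermediate
5 | 3-(prop-1-yn-1-yl)guaiazulene | CC#Cc1cc(C)c2cc(C(C)C)ccc(C)c1-2 | intermediate
6 | 4,7-dibromo-6-iodo-3-methyl-2-(guaiazulen-3-yl)-1H-inden-1-one | CC1=C(c2cc(C)c3cc(C(C)C)ccc(C)c2-3)C(=O)c2c(Br)c(I)cc(Br)c21 | intermediate
7 | 4,7-dibromo-2,6-bis(guaiazulen-3-yl)-3-methyl-1H-inden-1-one | CC1=C(c2cc(C)c3cc(C(C)C)ccc(C)c2-3)C(=O)c2c(Br)c(-c3cc(C)c4cc(C(C)C)ccc(C)c3-4)cc(Br)c21 | intermediate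
8 | 7-bromo-2,6-bis(guaiazulen-3-yl)-3-methyl-1-oxo-1H-indene-4-carbaldehyde | CC1=C(c2cc(C)c3cc(C(C)C)ccc(C)c2-3)C(=O)c2c(Br)c(-c3cc(C)c4cc(C(C)C)ccc(C)c3-4)cc(C=O)c21 | intermediate
9 | 2,6-bis(guaiazulen-3-yl)-3,7-dimethyl-1-oxo-1H-indene-4-carbaldehyde | CC1=C(c2cc(C)c3cc(C(C)C)ccc(C)c2-3)C(=O)c2c(C)c(-c3cc(C)c4cc(C(C)C)ccc(C)c3-4)cc(C=O)c21 | target

**Step count**
- Total step count: 6.
- Longest linear sequence: 5 (steps 2, 3, 4, 5, 6; the branch through steps 1, 3, 4, 5, 6 is equally long).

**Steps most likely to fail**

**Step 3.**
- *Risks:*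
  - CO may insert before the alkyne.
  - The strongly donating azulenyl group may turn the alkyne round.
  - The vinylpalladium may attack the 4-methyl group of its own azulene.
  - Compound 6 may react a second time at its remaining iodide.
- *Fallback:* it sets out from 2 and comes back at 6. Compound 2 is metalated at one of its two equivalent ring C–H positions with (tmp)MgCl·LiCl (tmp = 2,2,6,6-tetramethylpiperidide; THF, −40 °C). This gives (2,5-dibromo-3,6-diiodophenyl)magnesium chloride F1. Quenching with DMF gives 3,6-dibromo-2,5-diiodobenzaldehyde F2. The carbonyl carbon is then already in place. The classical CO-free Larock indenone annulation of this o-iodobenzaldehyde with 5 (Pd(OAc)2, Na2CO3, DMF, 100 °C) gives 6 through the more electron-poor iodide next to the formyl group.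

**Step 4.**
- *Risks:* the crowded iodide may couple slowly. Guaiazulene may also be arylated at C2 or at its 4-methyl group.
- *Fallback:* it sets out from 4 (made from 3 as in step 2) and 6, and comes back at 7. Iodine–magnesium exchange of 4 with iPrMgCl·LiCl (THF, −40 °C) gives guaiazulen-3-ylmagnesium chloride F3. ZnCl2 turns it into guaiazulen-3-ylzinc chloride F4. A Negishi coupling with 6 (Pd(PPh3)4, THF, rt) then fixes the azulene position in advance. At room temperature it touches only the iodide of 6 and spares the ketone.

**Step 5.**
- *Risks:* the bromide next to the carbonyl group may turn out to be the faster one. Formate may also simply remove a bromine.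
- *Fallback:* it sets out from 7 and comes back at 9, with the order of the two place-holder exchanges inverted. The Suzuki–Miyaura methylation (MeB(OH)2, 1.1 equiv, conditions of step 6, 60 °C) is run first on 7. It gives 4-bromo-2,6-bis(guaiazulen-3-yl)-3,7-dimethyl-1H-inden-1-one F5. The single bromide left is then formylated under the conditions of step 5, which gives 9 directly.

**Further compounds**
F1 | step 3 | (2,5-dibromo-3,6-diiodophenyl)magnesium chloride | Cl[Mg]c1c(I)c(Br)cc(I)c1Br
F2 | step 3 | 3,6-dibromo-2,5-diiodobenzaldehyde | O=Cc1c(I)c(Br)cc(I)c1Br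
F3 | step 4 | guaiazulen-3-ylmagnesium chloride | Cl[Mg]c1cc(C)c2cc(C(C)C)ccc(C)c1-2
F4 | step 4 | guaiazulen-3-ylzinc chloride | Cl[Zn]c1cc(C)c2cc(C(C)C)ccc(C)c1-2
F5 | step 5 | 4-bromo-2,6-bis(guaiazulen-3-yl)-3,7-dimethyl-1H-inden-1-one | CC1=C(c2cc(C)c3cc(C(C)C)ccc(C)c2-3)C(=O)c2c(C)c(-c3cc(C)c4cc(C(C)C)ccc(C)c3-4)cc(Br)c21
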